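The synthesis rests on opening the cyclohexenone at C7=C8. The core then becomes a cyclobutane (C4, C5, C10, C9) with one acetyl group on C5 and one on C9. The bridge C3–C2–C1–C11 is kept flat as an enone. The resulting precursor, 7,8-diacetyl-1,5,5-trimethylbicyclo[4.1.1]oct-3-en-2-one, is bisected by a symmetry plane that contains C4, C10 and the whole bridge and maps C5 onto C9. A chiral primary amine makes one of the two enantiotopic acetyl groups the nucleophile, closes the six-membered ring, and so fixes C4, C5, C9 and C10 in one operation. The meso diketone is released by glycol cleavage after a transannular crossed [2+2] photocycloaddition. C1–O and C3–O are installed afterwards.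

Key step: step 13

Assumption and locants: in every intermediate the core atoms are C1 (CH–O next to CMe2), C2, C3 (CH–O), C4 (C–Me), C5, C6 (C=O), C7, C8 (=C–Me), C9, C10, C11 (CMe2). All compounds before 23 are achiral or racemic, with one enantiomer drawn. Carbinol centres that are erased later (C3 in 7–14, C1 in 16–18) are left open.

Step 1
Reactants: 1 methyl 3-hydroxy-2,2-dimethylpropanoate
Product: 2 methyl 2,2-dimethyl-3-oxopropanoate
Conditions: TEMPO (1 mol %), KBr (10 mol %), NaOCl (1.1 equiv), NaHCO3, CH2Cl2/H2O, 0 °C
Reagents that add atoms: none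
Why: Nitroxyl/bleach (Anelli) oxidation of a primary alcohol; the aldehyde has no α-hydrogen, so enolisation and aldol loss are impossible, and no stereocentre is involved.

Step 2
Reactants: 2 methyl 2,2-dimethyl-3-oxopropanoate
Product: 3 methyl 2,2-dimethylbut-3-ynoate
Conditions: dimethyl (1-diazo-2-oxopropyl)phosphonate, K2CO3, MeOH, 0 °C to rt
Reagents that add atoms: dimethyl (1-diazo-2-oxopropyl)phosphonate CC(=O)C(=[N+]=[N-])P(=O)(OC)OC
Why: Ohira–Bestmann alkynylation (Seyferth–Gilbert homologation under carbonate/methanol) works best with non-enolisable aldehydes and leaves the hindered methyl ester untouched.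

Step 3
Reactants: 3 methyl 2,2-dimethylbut-3-ynoate; 4 butane-2,3-dione
Product: 6 methyl 5-hydroxy-2,2,5-trimethyl-6-oxohept-3-ynoate (racemic), via lithium acetylide 5 (not isolated)
Conditions: LiN(i-Pr)2, THF, −78 °C; cannulated into 4 (3 equiv), THF, −78 °C; H2O
Reagents that add atoms: lithium diisopropylamide [Li]N(C(C)C)C(C)C (lithium of 5)
Why: Acetylide 1,2-addition to a 1,2-diketone stops after one addition because of inverse addition to excess diketone and the deactivating α-alkoxide, and C8 forms as a racemate, which is harmless because the key precursor is achiral.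

Step 4
Reactants: 7 but-3-yn-2-ol
Product: 9 (E)-4-iodo-3-methylbut-3-en-2-ol, via vinylalane 8 (not isolated)
Conditions: Me3Al (3 equiv), Cp2ZrCl2 (25 mol %), CH2Cl2, 0 °C to rt; I2, THF, −30 °C; H2O
Reagents that add atoms: trimethylaluminium C[Al](C)C; iodine II
Why: Negishi zirconium-catalysed carboalumination adds methyl and aluminium syn with methyl on the internal carbon (C4), and iodinolysis with retention gives the E-iodide in which C3 is trans to the future C5–C6 bond.

Step 5
Reactants: 6 methyl 5-hydroxy-2,2,5-trimethyl-6-oxohept-3-ynoate; 9 (E)-4-iodo-3-methylbut-3-en-2-ol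
Product: 12 methyl (5R*,6S*,7E)-5,6,9-trihydroxy-2,2,5,6,8-pentamethyldec-7-en-3-ynoate, via dilithio alkenyl alkoxide 10 (not isolated), via bromomagnesium alkoxide 11 (not isolated)
Conditions: 9, t-BuLi (3 equiv), Et2O, −78 °C; separately 6, MeMgBr (1 equiv), THF, −78 °C; combined, −78 to −40 °C; H2O
Reagents that add atoms: tert-butyllithium [Li]C(C)(C)C (lithium of 10); methylmagnesium bromide C[Mg]Br (MgBr of 11)
Why: Cram-chelate-controlled carbonyl addition, in which the bromomagnesium alkoxide ties O–C8 to the C6 carbonyl and the alkenyllithium (iodine–lithium exchange with retention) enters past the slim alkynyl group rather than the methyl group, sets C6 like-meso to C8, the only relationship that later gives a cis-glycol.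

Step 6
Reactants: 12 methyl (5R*,6S*,7E)-5,6,9-trihydroxy-2,2,5,6,8-pentamethyldec-7-en-3-ynoate
Product: 13 (3E,5R*,6S*,7E)-2,2,5,6,8-pentamethyldeca-3,7-diene-1,5,6,9-tetraol
Conditions: NaAlH2(OCH2CH2OMe)2 (6 equiv), THF, 0 °C to rt; H2O
Reagents that add atoms: none
Why: Hydroxyl-directed trans-hydroalumination of the propargylic alcohol gives the E-alkene C9=C10, and the same aluminium hydride reduces the ester to the C1 carbinol, so two adjustments cost one step.

Step 7
Reactants: 13 (3E,5R*,6S*,7E)-2,2,5,6,8-pentamethyldeca-3,7-diene-1,5,6,9-tetraol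
Product: 14 (4R*,5S*)-4-[(E)-4-hydroxy-3,3-dimethylbut-1-enyl]-5-[(E)-3-hydroxy-2-methylbut-1-enyl]-4,5-dimethyl-2-phenyl-1,3,2-dioxaborolane (alkenyl arms cis)
Conditions: PhB(OH)2 (1.05 equiv), MgSO4, CH2Cl2, rt
Reagents that add atoms: phenylboronic acid OB(O)c1ccccc1
Why: Boronic ester formation is neutral, selects the 1,2-diol because only it gives a five-membered pinacol-type ring, avoids the acid that would ionise the bis-allylic glycol, and holds the two alkenyl arms cis.

Step 8
Reactants: 14 phenylboronate diol
Product: 15 keto aldehyde: the same cis-dialkenyl phenylboronate with C1 as CHO and C3 as methyl enone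
Conditions: Dess–Martin periodinane (2.4 equiv), NaHCO3, CH2Cl2, 0 °C to rt
Reagents that add atoms: none
Why: Dess–Martin oxidation converts the allylic carbinol C3 into the methyl enone and the neopentyl carbinol C1 into a non-enolisable aldehyde in one operation and erases the undefined C3 centre.

Step 9
Reactants: 15 keto aldehyde
Product: 16 ten-membered (E,E)-dienone: ring C1–C2–C3–C4=C5–C6–C8–C9=C10–C11 with C1–OH and C3=O, and the C6/C8 glycol as a cis-fused phenylboronate
Conditions: slow addition of 15 to LiN(i-Pr)2 (1.2 equiv), THF (final 2 mM), −78 °C; AcOH, −78 °C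
Reagents that add atoms: none
Why: Intramolecular kinetic lithium-enolate aldol addition (macroaldolisation) should work because C2H3 is the only acidic site, the aldehyde cannot enolise, lithium bridges both oxygens, and the gem-dimethyl group and cis-dioxaborolane pre-fold the chain; the new C1 centre needs no control because step 11 removes it.

Step 10
Reactants: 16 ten-membered (E,E)-dienone
Product: 17 tricyclic ketol: cyclobutane C4–C5–C10–C9 with the C6–C8 boronate bridge on C5/C9 on one face and the bridge C3(=O)–C2H2–C1H(OH)–C11Me2 on C4/C10 on the other face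
Conditions: hν (350 nm, Pyrex), degassed MeCN (5 mM), 0 °C
Reagents that add atoms: none
Why: Transannular crossed enone–alkene [2+2] photocycloaddition, a mode known for medium-ring 1,5-dienones, bonds C5 to C10 in the triplet enone by 1,5-closure (rule of five) and then couples C4 with C9, and because the two tethers can only end on opposite faces of the cyclobutane, C4, C5, C9 and C10 are set in the required relative sense.

Step 11
Reactants: 17 tricyclic ketol
Product: 19 meso tricyclic enone (C3=O, C1=C2 cis in the seven-membered ring, boronate retained), via mesylate 18 (not isolated)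
Conditions: MsCl, Et3N, CH2Cl2, 0 °C; then DBU, rt
Reagents that add atoms: methanesulfonyl chloride CS(=O)(=O)Cl (mesyl group of 18)
Why: Mesylation followed by E1cB elimination through the C2 enolate, the only enolisable position of the C3 ketone, gives the ring-cis enone and restores the mirror plane.

Step 12
Reactants: 19 meso tricyclic enone
Product: 21 meso 7,8-diacetyl-1,5,5-trimethylbicyclo[4.1.1]oct-3-en-2-one (both acetyl groups on the face away from the four-carbon bridge), via cis-diol 20 (not isolated)
Conditions: NaIO4 (3 equiv), THF/pH 7 phosphate buffer, rt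
Reagents that add atoms: none
Why: In this Malaprade cleavage periodate drains the small hydrolysis equilibrium of the boronate, the rigid eclipsed cis-diol cleaves fast with relief of bicyclo[2.1.1]hexane strain, and the neutral ammonium-free medium should deliver both acetyl groups without epimerisation or premature aldol reaction.

Step 13
Reactants: 21 meso 7,8-diacetyl-1,5,5-trimethylbicyclo[4.1.1]oct-3-en-2-one
Product: 23 tricyclic bis-enone (C6=O on C5, C7=C8(Me) on C9, bridge enone unchanged, single enantiomer), via ketol 22 (not isolated)
Conditions: 9-amino-9-deoxy-epi-quinine (20 mol %), AcOH (60 mol %), toluene, −15 °C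
Reagents that add atoms: none
Why: The primary amine condenses with one methyl ketone to give the less substituted enamine (C6=C7), the protonated quinuclidine of the same catalyst holds the second carbonyl by a hydrogen bond so that C7 adds to C8, and loss of water from ketol 22 followed by hydrolysis releases 23 and the catalyst. The closest known reaction is the cinchona-primary-amine-catalysed desymmetrising aldol condensation of 4-substituted heptane-2,6-diones to 3-methylcyclohex-2-enones, and 21 is a doubly bridged member of that class. The one new ring (C5–C6–C7–C8–C9 closed through C4 or C10) forms in the 6-(enolendo)-exo-trig mode, helped by the 1,3-diaxial position of the two acetyl groups on the puckered cyclobutane. No bond to C4, C5, C9 or C10 is made or broken; these four carbons become true stereocentres the moment C5 and C9 differ, so all four are controlled by one element, the catalyst's choice between the enantiotopic acetyl groups. The step needs group selectivity, which comes from the catalyst alone because the flat C1=C2–C3=O bridge lies in the symmetry plane, and it needs enamine formation at CH3, which is secured because an enamine toward C5 or C9 would place an exocyclic double bond on the cyclobutane. It also needs an inert bridge enone, which is secured because C3 is flanked by quaternary C4 and sits on the opposite face out of reach of C7, and the weakly acidic buffer avoids enolates that could open the ring by retro-Michael cleavage.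

Step 14
Reactants: 23 tricyclic bis-enone
Product: 25 β-hydroxy ketone (C1–OH on the side of C9, C3=O, C6 enone intact), via pinacol boronate 24 (not isolated)
Conditions: CuCl (5 mol %), (R,R)-QuinoxP* [2,3-bis(tert-butylmethylphosphino)quinoxaline] (6 mol %), NaOt-Bu (10 mol %), B2pin2 (1.1 equiv), MeOH (2 equiv), THF, 0 °C; then NaBO3·4H2O, THF/H2O, rt
Reagents that add atoms: bis(pinacolato)diboron CC1(C)OB(OC1(C)C)B1OC(C)(C)C(C)(C)O1 (boryl group of 24); sodium perborate [Na+].[O-]OB=O (hydroxyl oxygen of 25)
Why: In this copper-catalysed enantioselective conjugate borylation with stereoretentive C–B oxidation the boryl-copper species should attack the β-monosubstituted bridge enone much faster than the β,β-disubstituted C7=C8 enone, and since the two faces of the bridge differ only remotely the chiral diphosphine decides C1 (its mirror image is equally available if the sense is opposite).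

Step 15
Reactants: 25 β-hydroxy ketone
Product: 26 anti-1,3-diol (C1–OH toward C9, C3–OH toward C5)
Conditions: Me4NBH(OAc)3 (5 equiv), MeCN/AcOH (1:1), −25 °C
Reagents that add atoms: none
Why: In the Evans–Saksena reduction the C1 hydroxyl binds the triacetoxyborohydride and delivers hydride to the same face of the C3 carbonyl, which puts the C3 hydroxyl on the opposite face, while the undirected C6 enone is left alone.

Step 16
Reactants: 26 anti-1,3-diol; 27 tiglic acid
Product: 28 target CNP0236543.5 (C1,C3-ditiglate)
Conditions: 27 (6 equiv), 2,4,6-trichlorobenzoyl chloride (6 equiv), Et3N, toluene, rt; then 26, DMAP, 80 °C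
Reagents that add atoms: none
Why: Yamaguchi esterification through the mixed anhydride and the acylpyridinium ion is strong enough for two neopentyl-type secondary alcohols, touches no stereocentre, and the E-tiglate is the stable geometric isomer.

Compound list
1 | methyl 3-hydroxy-2,2-dimethylpropanoate | COC(=O)C(C)(C)CO | starting material
2 | methyl 2,2-dimethyl-3-oxopropanoate | COC(=O)C(C)(C)C=O | intermediate
3 | methyl 2,2-dimethylbut-3-ynoate | COC(=O)C(C)(C)C#C | intermediate
4 | butane-2,3-dione | CC(=O)C(C)=O | starting material
5 | lithium acetylide of 3 (not isolated) | [Li]C#CC(C)(C)C(=O)OC | intermediate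
6 | methyl 5-hydroxy-2,2,5-trimethyl-6-oxohept-3-ynoate (racemic) | COC(=O)C(C)(C)C#CC(C)(O)C(C)=O | intermediate
7 | but-3-yn-2-ol (racemic) | CC(O)C#C | starting material
8 | (E)-vinylalane, O-aluminated (not isolated) | C[Al](C)/C=C(\C)C(C)O[Al](C)C | intermediate
9 | (E)-4-iodo-3-methylbut-3-en-2-ol | CC(O)/C(C)=C/I | intermediate
10 | dilithio alkenyl alkoxide from 9 (not isolated) | [Li]/C=C(\C)C(C)O[Li] | intermediate
11 | bromomagnesium alkoxide of 6 (not isolated) | COC(=O)C(C)(C)C#CC(C)(O[Mg]Br)C(C)=O | intermediate
12 | methyl (5R*,6S*,7E)-5,6,9-trihydroxy-2,2,5,6,8-pentamethyldec-7-en-3-ynoate | COC(=O)C(C)(C)C#C[C@@](C)(O)[C@@](C)(O)/C=C(\C)C(C)O | intermediate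
13 | (3E,5R*,6S*,7E)-2,2,5,6,8-pentamethyldeca-3,7-diene-1,5,6,9-tetraol | OCC(C)(C)/C=C/[C@@](C)(O)[C@@](C)(O)/C=C(\C)C(C)O | intermediate
14 | cis-dialkenyl phenylboronate diol | OCC(C)(C)/C=C/[C@@]1(C)OB(c2ccccc2)O[C@@]1(C)/C=C(\C)C(C)O | intermediate
15 | cis-dialkenyl phenylboronate keto aldehyde | O=CC(C)(C)/C=C/[C@@]1(C)OB(c2ccccc2)O[C@@]1(C)/C=C(\C)C(C)=O | intermediate
16 | ten-membered (E,E)-dienone with C1–OH, boronate cis-fused at C6/C8 | OC1CC(=O)/C(C)=C/[C@]2(C)OB(c3ccccc3)O[C@]2(C)/C=C/C1(C)C | intermediate
17 | tricyclic ketol (boronate oxygens drawn on the C4 side; the other orientation serves equally) | OC1CC(=O)[C@@]2(C)[C@@H]3[C@]4(C)OB(c5ccccc5)O[C@]4(C)[C@H]2[C@@H]3C1(C)C | intermediate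
18 | C1 mesylate of 17 (not isolated) | CS(=O)(=O)OC1CC(=O)[C@@]2(C)[C@@H]3[C@]4(C)OB(c5ccccc5)O[C@]4(C)[C@H]2[C@@H]3C1(C)C | intermediate
19 | meso tricyclic enone boronate | O=C1C=CC(C)(C)[C@@H]2[C@H]3[C@]4(C)OB(c5ccccc5)O[C@]4(C)[C@@H]2[C@@]13C | intermediate
20 | meso cis-diol (not isolated) | O=C1C=CC(C)(C)[C@@H]2[C@H]3[C@](C)(O)[C@](C)(O)[C@@H]2[C@@]13C | intermediate
21 | meso 7,8-diacetyl-1,5,5-trimethylbicyclo[4.1.1]oct-3-en-2-one | O=C1C=CC(C)(C)[C@@H]2[C@@H](C(C)=O)[C@@]1(C)[C@H]2C(C)=O | intermediate
22 | ketol, C8 carbinol centre open (not isolated) | O=C1C=CC(C)(C)[C@@H]2[C@H]3C(=O)CC(C)(O)[C@@H]2[C@@]13C | intermediate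
23 | tricyclic bis-enone | O=C1C=CC(C)(C)[C@@H]2[C@H]3C(=O)C=C(C)[C@@H]2[C@@]13C | intermediate
24 | C1 pinacol boronate (not isolated) | O=C1C[C@@H](B2OC(C)(C)C(C)(C)O2)C(C)(C)[C@@H]2[C@H]3C(=O)C=C(C)[C@@H]2[C@@]13C | intermediate
25 | C1 β-hydroxy ketone | O=C1C[C@@H](O)C(C)(C)[C@@H]2[C@H]3C(=O)C=C(C)[C@@H]2[C@@]13C | intermediate
26 | anti-1,3-diol | O[C@@H]1C[C@@H](O)C(C)(C)[C@@H]2[C@H]3C(=O)C=C(C)[C@@H]2[C@@]13C | intermediate
27 | tiglic acid | C/C=C(\C)C(O)=O | starting material
28 | CNP0236543.5 | C/C=C(\C)C(=O)O[C@@H]1C[C@@H](OC(=O)/C(C)=C/C)[C@@]2(C)[C@@H]3C(=O)C=C(C)[C@H]2[C@@H]3C1(C)C | target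

Total step count: 16. Longest linear sequence: 15 (steps 1–3 and 5–16).

Steps most likely to fail

Step 9. Oligomerisation may outrun closure of the strained ten-membered ring, the amide base may attack the aldehyde, or the aldolate may revert. The fallback sets out from 15. Internal-quench silylation (LiN(i-Pr)2, Me3SiCl, THF, −100 °C) gives the silyl enol ether aldehyde F1. N-Bromosuccinimide then gives the bromomethyl ketone aldehyde F2. SmI2 (THF, −78 °C, high dilution) reduces the carbon–bromine bond to a samarium enolate whose trivalent metal binds the aldehyde before the C1–C2 bond forms. This intramolecular Reformatsky-type closure is established for medium rings, and it comes back to the route at 16.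

Step 10. Energy-wasting E/Z isomerisation, Cope rearrangement of the 1,5-diene, or hydrogen abstraction by the n,π* state may compete with cycloaddition. The fallback sets out from 16. Methylenation of the C3 carbonyl with Cp2Ti(µ-CH2)(µ-Cl)AlMe2 gives the ten-membered 1,3-diene F3. Visible-light triplet sensitisation (Ir[dF(CF3)ppy]2(dtbbpy)PF6, 450 nm, MeCN) excites only the diene, which has no carbonyl photochemistry, and the same crossed closure gives the methylidene tricycle F4. Ozonolysis (O3, then Me2S) of its only alkene comes back to the route at 17.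

Step 13. Discrimination between the two acetyl groups may be weak. Uncatalysed ring closure of the closely held diketone may erode the enantiomeric purity. Epimerisation at C5/C9 or retro-Michael opening may consume the substrate. If only the sense is wrong, the quinidine-derived pseudo-enantiomer of the catalyst is used. The fallback sets out from 21. Enantioselective deprotonation with C2-symmetric lithium bis(1-phenylethyl)amide (used as whichever enantiomer enolises the C5 acetyl) and Me3SiCl as internal quench (THF, −100 °C) differentiates the methyl ketones stoichiometrically and gives the mono silyl enol ether F5. BF3·OEt2 (CH2Cl2, −78 °C) triggers an intramolecular Mukaiyama aldol addition to ketol 22. Acid-catalysed dehydration (p-TsOH, benzene, 40 °C) comes back to the route at 23.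

Further compounds
F1 | step 9 | silyl enol ether aldehyde | O=CC(C)(C)/C=C/[C@@]1(C)OB(c2ccccc2)O[C@@]1(C)/C=C(\C)C(=C)O[Si](C)(C)C
F2 | step 9 | bromomethyl ketone aldehyde | O=CC(C)(C)/C=C/[C@@]1(C)OB(c2ccccc2)O[C@@]1(C)/C=C(\C)C(=O)CBr
F3 | step 10 | ten-membered 1,3-diene (C3 methylidene) | OC1CC(=C)/C(C)=C/[C@]2(C)OB(c3ccccc3)O[C@]2(C)/C=C/C1(C)C
F4 | step 10 | methylidene tricycle | OC1CC(=C)[C@@]2(C)[C@@H]3[C@]4(C)OB(c5ccccc5)O[C@]4(C)[C@H]2[C@@H]3C1(C)C
F5 | step 13 | mono silyl enol ether of 21 (enol ether on the C5 acetyl) | O=C1C=CC(C)(C)[C@@H]2[C@@H](C(=C)O[Si](C)(C)C)[C@@]1(C)[C@H]2C(C)=O
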